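The readings were generated by integration from invented constants; noise was put on by code.

1. A closed flask of constant volume keeps a balance: D charged stays D, becomes J, or goes unread. In the north run at 40.0 min, D holds 33 %, J 57 % and the unread rest 10.0 %. So the reckoning works with f, the fraction of D left.

the same everywhere: D 0.075 M; E 0.0825 M

| run | Z | Q | temperature | remark | time |
|---|---|---|---|---|---|
| north-west | 0.075 M | 24 µM | 40 °C | run made earlier |  |
| north | 0.075 M | 35 µM | 73 °C | run made earlier |  |
| Wednesday's | 0.0750 M | 47 µM | 65 °C |  | 1.0 h |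
| Sunday's | 0.0750 M | 47 µM | 45 °C |  | 1.0 h |
| Saturday's | 0.0750 M | 47 µM | 85 °C |  | 1.0 h |
| Tuesday's | 0.0750 M | 47 µM | 25 °C |  | 1.0 h |

north-west run (percent of the D charged)

| time / h | J / % | D / % |
|---|---|---|
| 0.500 | 15 | 63 |
| 0.833 | 19 | 52 |
| 1.00 | 17 | 49 |
| 1.50 | 21 | 38 |
| 2.50 | 24 | 27 |

north run (percent of the D charged)

| time / min | J / % | D / % |
|---|---|---|
| 8.00 | 40 | 53 |
| 15.0 | 49 | 42 |
| 20.0 | 54 | 38 |
| 30.0 | 54 | 35 |
| 40.0 | 57 | 33 |

(each reading ± 1.5 percentage points)

* which flask leads in amount of J, in percent of the D charged ("all alike" within 1.5 percentage points) (Wednesday's / Sunday's / Saturday's / Tuesday's / all alike)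
* how much J is there at the end, in percent of the D charged: Wednesday's
* how much J is there at the end, in percent of the D charged: Sunday's
* how much J is there at the end, in percent of the D charged: Saturday's
* how much J is there at the end, in percent of the D charged: Tuesday's



2. E is charged at 1.10 times D, so [D] and [E] fall nearly together, and g = 1/f − 1 should climb with time while Q lasts. In the north-west run, g goes from 0.587 at 0.500 h to 2.70 at 2.50 h.

3. The north run slows instead: g reads 1.63 at 20.0 min and 2.03 at 40.0 min. The gain over the second 20.0 min reads 0.244 of that over the first, which, if Q fades exponentially, reads as a lifetime of Q of 14.2 min in the north run.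

4. The end value of g reckoned for the north run is the reach, 2.16: the lifetime of Q divided by the time fresh Q takes to halve D. That second time is 6.57 min, and f ends at 1/(1 + reach).

5. My reckoning for Saturday's assumes that its Q lasts no longer than the north lifetime: 1.0 h is longer than that lifetime, so Saturday's is taken to end near its reach. Assuming further that reach grows in proportion to [Q], Saturday's reach reckons to 2.90. With the selectivity read in the north run, J per D consumed, of 0.851, J reckons to 63.3 %. Both values are carried over from 73 °C.

6. The forecast names Wednesday's, with 60 % there, 32 % for Sunday's, 57 % for Saturday's and 8 % for Tuesday's: “The optimum is intermediate; 85 °C is the least certain.” My Saturday's figure stands above its figure.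

7. The flasks give:

    Z + E + Q → Q + L (k = 2.00 /M²/s, Ea = 38.0 kJ/mol)
    D + E + Q → Q + J (k = 76.0 /M²/s, Ea = 39.0 kJ/mol)
    Q + J → G (k = 8.30 × 10⁻⁴ /M/s, Ea = 65.0 kJ/mol)
    J ⇌ X (K = 6.90, k = 8.70 × 10⁻⁴ /s, Ea = 87.0 kJ/mol, ΔH = −64.0 kJ/mol)
    (constants at 25 °C)

Saturday's leads with 61.8 %, against 57.7 % for Wednesday's, 31.3 % for Sunday's and 15.0 % for Tuesday's. Saturday's D stands at 32.5 % after 1.00 h and 32.5 % after 10.0 h, with Q at 0 %. Saturday's reach is therefore 2.08, less than the reckoned one, and its J per D consumed is 0.915. The flask like Saturday's but with 8.0 × 10⁻⁵ M of Q ends with D at 24.6 %, a reach of 3.07. That reach with Saturday's share reckons to 69.0 % of J, and that flask holds 69.0 %.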